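The constants were chosen freely; the flask was simulated.

At early times the electrophile in each flask is taken by two partners at once, the nucleophile and the protic impurity, and we follow the rate of that loss.

all flasks: electrophile 0.42 M; protic impurity 0.210 M; time 6.0 h
- Tuesday's: nucleophile 0.640 M
- Wednesday's: nucleophile 0.380 M
- Sunday's: nucleophile 0.490 M

    electrophile + nucleophile ⇌ acid set free + target (K1 = 0.72, k1 = 0.015 M⁻¹ min⁻¹)
    nucleophile + acid set free ⇌ protonated nucleophile, settled at all times (K2 = 1500 M⁻¹)
    electrophile + protic impurity → quenched substrate (k3 = 0.032 M⁻¹ min⁻¹)
    target → over-reaction product (k4 = 6.7 × 10⁻⁴ min⁻¹)

- part of the electrophile that has reacted at the end, Tuesday's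
- part of the electrophile that has reacted at the end, Wednesday's
- part of the electrophile that has reacted at the end, Sunday's
- what raising the concentration of nucleophile from its lowest to its highest value here does to the part of the electrophile that has reacted (changes below 5 percentage points count as none) (it rises / it falls / no change)

Just after the start of Sunday's, the forward first step uses electrophile 1.1 times as fast as the quench, so that flask begins near the even case. We take this even case as our zero and drop the way back.

On Wednesday's, the second equilibrium constant times c(nucleophile) starts at 570, far above one, so we count 2 nucleophiles per turnover of the first step, the second ending as protonated nucleophile. Per unit of accumulated c(electrophile)·time, the nucleophile then falls fractionally at 0.0300 M⁻¹ min⁻¹ and the impurity at 0.032 M⁻¹ min⁻¹, nearly the same. We set both to their mean, κ = 0.0310 M⁻¹ min⁻¹. The two partners then shrink by one common factor and act as a single partner.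

Its charge is the capacity, C = c(nucleophile)/2 + c(protic impurity), the electrophile a flask can take up at 2 nucleophiles per turnover. For Sunday's, C is 0.455 M, and the starting loss per electrophile, κC, is 0.0141 min⁻¹. The rate is κ·c(electrophile)·(capacity left), plain second order, so it is slowed by two factors. With d = C − c(electrophile), both taken at the charge, the share of capacity left over the share of electrophile left becomes E = exp(dκt), and the share of electrophile left is d/(EC − c(electrophile)):

Sunday's: d = 0.0350 M, E = 1.48, left 13.9%

Tuesday's: C = 0.530 M, E = 3.41, left 7.92%

Wednesday's: C = 0.400 M, E = 0.800, left 20.0%

So we expect the part of the electrophile that has reacted to rise by 12 percentage points from Wednesday's to Tuesday's. Wednesday's capacity is smaller than its electrophile charge, which makes the lumped partner the limiting reagent in that flask.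

The forecast gives 92% (90% to 94%) for Tuesday's, 80% (77% to 82%) for Wednesday's and 86% (83% to 88%) for Sunday's, and says it rises, holding that “the nucleophile charge sets how fast the electrophile keeps being consumed alongside the impurity quench”.

The simulation gives 91.9% for Tuesday's, 80.0% for Wednesday's and 86.0% for Sunday's: it rises, by 12 points. Left for 60.0 h, Wednesday's has reacted 94.2% of its electrophile, and its capacity stands at 95.2% of that charge.

Take a flask like Sunday's with 0.084 M of protic impurity. Its capacity is 0.329 M, E is 0.362, and the reckoning gives 69.8% reacted. The simulation gives 69.5%.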